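## The problem

The target (20) consists of two flavan-3-ol units: the upper one with benzo ring A, pyran ring C and catechol ring B, the lower one with benzo ring D, pyran ring F and catechol ring E. They are joined by one bond from the doubly benzylic sp3 carbon C4 of ring C to C6 of ring D. C6 lies between two oxygen-bearing carbons and is the less reactive of the two free positions of ring D, so the link must be steered away from C8 and made in a crowded place. There are five stereocentres. C2 (R) and C3 (S) of ring F are those of (+)-catechin (1) and can be bought. C2 (S), C3 (R) and C4 (R) of ring C form an all-trans triad of the series enantiomeric to natural fisetinidol and must be created. The centres of ring F are too remote to steer anything in ring C, but a ring D substituent at C4 screens one face of ring C and can pass its configuration on to C2 and C3. Nine free hydroxyl groups make the compound sensitive to oxidation and base, and the interflavan bond and the benzylic C2–O1 bonds do not tolerate strong acid, so the phenols stay masked until a last, neutral step. The enabling feature is the segment O1–C2(ring B)–C3(OH) of ring C: it is the anti-Markovnikov hydrate of an enol ether O1–C2=C3. The C2=C3 bond can therefore be closed by metathesis between a 1-arylvinyl ether on the ring A oxygen and a vinyl group on C4, and the flat flav-2-ene then takes up H and OH on the face away from ring D.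

## Retrosynthesis

**Deprotection.** The eight O–benzyl bonds of 20 and a C8–Br bond on ring D are cut last, back to 19. Benzyl is preferred to silyl or acetal groups because all eight ethers and the bromine that caps C8 fall in one hydrogenolysis under neutral to slightly basic conditions. 19 is no simpler in skeleton, but it is stable and chromatographable. The forward step must cleave aryl–O–benzyl and aryl–Br bonds and leave the benzylic C2–O1 and C4–aryl bonds alone.

**Hydration of the enol ether.** In 19 the C3–O and C2–H bonds are disconnected, which leads through borane 18 to flav-2-ene 17. The neighbouring cuts (C2–O1 by etherification, C4–C6 by cation capture) would both need C2 and C3 in place beforehand in the unnatural series. This cut derives both from C4, and 17 has one upper stereocentre where 19 has three. The forward reaction must put boron on C3 and deliver H and B to the face opposite ring D.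

**Ring C (key disconnection).** The C2=C3 bond of 17 is cut to diene 16, an aryl 1-arylvinyl ether with a vinyl group on the diarylmethine carbon. A cyclodehydration of a ketone onto the phenol (cut at C2–O1) would place the C4 centre β to a carbonyl group. The metathesis cut keeps C4 away from any enolisable position and draws ring B from an ester. 16 is acyclic in its upper half and has a single new stereocentre. The forward reaction must join a monosubstituted alkene with a 1,1-disubstituted enol ether in a six-membered ring without migration of the doubly benzylic allylic double bond.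

**Enol ether and ring B.** The C=CH2 unit of 16 is traced to the carbonyl of aryl ester 15, and the ester C–O bond to phenol 13 and acid 14. This is preferred to a C–O coupling of 13 with an α-halostyrene because esterification and ester methylenation are routine and ring B then comes from a catalogue acid. 13 is the bare 2-(1-arylallyl)phenol. Forward, the acylation must be non-basic and the methylenation must take the ester carbonyl in the presence of the vinyl group.

**The interflavan bond.** After return to silyl ether 12, the C4–C6 bond is cut with allylic transposition (SN2′ retron) to arylmagnesium 11 and cinnamyl phosphate 10. The polarity is deliberate. A cinnamyl phosphate on the tri-oxygenated ring D would ionise far too easily and cost four more steps, whereas ring D as the nucleophile is one operation from iodide 5. A Friedel–Crafts union at this bond was set aside because it gives no control of C4. The cut splits the molecule into two halves of similar size, neither with a stereocentre still to be made. Forward, the copper catalyst must give the branched product and select one face with a hindered aryl nucleophile. The ring A oxygen carries a silyl group because it leaves with fluoride.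

**Ring A piece.** 10 goes back through alcohol 9 and ester 8 to aldehyde 7 (C=C cut, Wittig retron) and to the commercial phenol 6. This is the most reliable access to an (E)-cinnamyl alcohol. The steps only require that the aryl silyl ether survives, which rules out basic olefination conditions.

**Ring D piece.** 11 arises from iodide 5 by halogen–metal exchange. The C6–I, C8–Br and O–benzyl bonds are then removed in turn through 4, 3 and 2 to (+)-catechin (1). Electrophiles attack benzylated 1 at C8 first, so C6 cannot be addressed directly. Bromine is therefore placed at C8 as a cap, iodine then goes to C6, and the iodide/bromide pair lets the exchange pick C6. The cap costs no extra step because the final hydrogenolysis removes it.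

## Roads not taken

**Alternative 1:** The cut is the interflavan bond itself. An upper unit with a leaving group at C4 is tied through its 3-oxygen and a diisopropylsilylene to the 5-oxygen of a lower catechin unit. A silyl triflate ionises C4, and the tethered C6 closes a seven-membered siladioxepine to give the bridged dimer A1.
- Merits: the bond is made by cation capture, which is indifferent to the crowding that burdens step 9 of the chosen route, and the tether fixes C6 over C8 without a halogen cap. In both respects this road is better.
- Weak points: the cation precursor belongs to the unnatural (2S,3R) series, so ring C with C2 and C3 must be made by asymmetric synthesis before the key step. The lower unit needs a free 5-hydroxyl beside a protected 7-hydroxyl, which 1 does not offer readily. A tether anchored on O3 most easily delivers ring D to the face that carries O3, whereas A1 needs the seven-membered ring to span a trans C3–O/C4–aryl pair. Tether installation and removal add steps.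
- Comparison: the chosen plan sets against the easier bond formation that one controlled centre (C4) generates the whole upper triad from an achiral aldehyde and acid, and that the C4 configuration does not depend on the geometry of a tether.

**Alternative 2:** The cut runs through ring D. The C4a–C5 bond of the lower unit is formed last, by intramolecular Claisen condensation of the dienolate of a cyclic vinylogous ester (the future ring F) onto a methyl ester with a lithium amide base. Tautomerisation gives the aromatic ring D of A2.
- Merits: the C6/C8 question disappears because ring D does not exist when the C4–carbon bond is made, and that bond goes to an enolisable chain carbon, not to a hindered arene. Here it is superior to the chosen plan. The free 5- and 7-hydroxyls of A2 are no drawback.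
- Weak points: 1 can no longer be used. Ring F with its (2R,3S) centres, the complete upper unit and the connecting polyketide chain must all be built, giving a long linear sequence. The folding step must choose the γ-carbon of the dienolate over the α-carbon on a substrate with several acidic sites, and this is not established for a substrate of this size.
- Comparison: should the hindered aryl–carbon bond formation of the chosen plan fail altogether, this is the most fundamental way round it. The chosen plan sets against it the purchase of both ring F centres and a 15-step total.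

**Alternative 3:** The upper unit is first joined at C4 to a symmetric triphenol, so no regiochemical question arises, and ring F is then annulated. An aryl ether carrying a terminal epoxide cyclises under a Lewis acid or in a fluorinated alcohol. The ring D carbon ortho to the ether oxygen attacks the terminal epoxide carbon (6-endo), forming C4–C4a and the 3-hydroxyl of A3.
- Merits: symmetry solves C6 against C8 more cleanly than the bromine cap, which costs two halogenations and a late dehalogenation. The ring F centres can come from a catalytic asymmetric epoxidation, and A3 has its ring F hydroxyl already differentiated.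
- Weak points: it again needs an upper C4 electrophile of the unnatural series. One of three phenols (the one para to the upper unit) must be alkylated selectively at a secondary, electron-rich benzylic carbon with clean inversion. The epoxide opening must prefer 6-endo to 5-exo. The acid has to be tolerated by an ionisable bond between C4 and a phloroglucinol-type ring.
- Comparison: in regiocontrol this road is better. The chosen plan sets against it that the upper triad needs no preformed flavan-3-ol, that ring F is bought, and that the step count is much lower.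

Key step: step 13

Assumptions:
- 6 and 14 are taken as catalogue compounds; each is otherwise one or two routine steps from 2,4-dihydroxybenzaldehyde or 3,4-dihydroxybenzoic acid.
- Which antipode of the C2-symmetric NHC ligand of step 9 gives the (R) centre must be fixed in the first runs. The two C4 epimers are diastereomers and can be told apart and separated.
- The diarylmethine carbon of 12–17 is (R) because the ring D carbon (two oxygen-bearing ortho carbons) outranks the ring A carbon.
- Flavan numbering is used throughout. The C8 bromine on ring D is a spectator from 3 to 19.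

## Route

Step 1
Reactants: 1 (+)-catechin
Product: 2 5,7,3',4'-tetra-O-benzyl-(+)-catechin
Conditions: BnBr (4.4 equiv), K2CO3, DMF, 0 °C → rt
Reagents that add atoms: benzyl bromide, BrCc1ccccc1
Why: Williamson O-benzylation of the four phenols with carbonate as base; the secondary C3 alcohol is not ionised and C2/C3 are untouched, the low temperature limiting C-benzylation of ring D.

Step 2
Reactants: 2 5,7,3',4'-tetra-O-benzyl-(+)-catechin
Product: 3 8-bromo-5,7,3',4'-tetra-O-benzyl-(+)-catechin
Conditions: NBS (1.0 equiv), CH2Cl2, −78 → 0 °C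
Reagents that add atoms: N-bromosuccinimide, O=C1CCC(=O)N1Br
Why: Electrophilic aromatic bromination; in 5,7-di-O-benzylflavans C8 reacts first, so one equivalent of NBS places the bromine that caps C8 until the last step.

Step 3
Reactants: 3 8-bromo-5,7,3',4'-tetra-O-benzyl-(+)-catechin
Product: 4 8-bromo-3,5,7,3',4'-penta-O-benzyl-(+)-catechin
Conditions: NaH, BnBr, n-Bu4NI (cat.), DMF, 0 °C → rt
Reagents that add atoms: benzyl bromide, BrCc1ccccc1
Why: Williamson etherification of the C3 alkoxide; the ether is needed because a free hydroxyl would quench the arylmagnesium of step 9.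

Step 4
Reactants: 4 8-bromo-3,5,7,3',4'-penta-O-benzyl-(+)-catechin
Product: 5 8-bromo-6-iodo-3,5,7,3',4'-penta-O-benzyl-(+)-catechin
Conditions: NIS (1.1 equiv), CH2Cl2/MeCN, 0 °C → rt, dark (cat. CF3CO2H if slow)
Reagents that add atoms: N-iodosuccinimide, O=C1CCC(=O)N1I
Why: Second electrophilic aromatic substitution (iodination) at C6, the only free position of the tri-oxygenated ring D, which is far more electron-rich than the catechol ether ring E; it parallels the familiar 6,8-dihalogenation of such flavans.

Step 5
Reactants: 6 4-(benzyloxy)-2-hydroxybenzaldehyde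
Product: 7 4-(benzyloxy)-2-[(tert-butyldimethylsilyl)oxy]benzaldehyde
Conditions: TBSCl, imidazole, DMF, rt
Reagents that add atoms: tert-butyldimethylsilyl chloride, CC(C)(C)[Si](C)(C)Cl
Why: Imidazole-promoted silylation of the phenol; the aryl silyl ether tolerates ylide, hydride and Grignard reagents and later leaves with fluoride without acid or strong base.

Step 6
Reactants: 7 4-(benzyloxy)-2-[(tert-butyldimethylsilyl)oxy]benzaldehyde
Product: 8 ethyl (E)-3-{4-(benzyloxy)-2-[(tert-butyldimethylsilyl)oxy]phenyl}acrylate
Conditions: Ph3P=CHCO2Et, toluene, 80 °C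
Reagents that add atoms: ethyl (triphenylphosphoranylidene)acetate, CCOC(=O)C=P(c1ccccc1)(c1ccccc1)c1ccccc1
Why: Wittig olefination with a stabilised ylide under neutral conditions gives the (E)-cinnamate and spares the aryl silyl ether.

Step 7
Reactants: 8 ethyl (E)-3-{4-(benzyloxy)-2-[(tert-butyldimethylsilyl)oxy]phenyl}acrylate
Product: 9 (E)-3-{4-(benzyloxy)-2-[(tert-butyldimethylsilyl)oxy]phenyl}prop-2-en-1-ol
Conditions: i-Bu2AlH (2.5 equiv), CH2Cl2, −78 °C; aq. KNaC4H4O6
Reagents that add atoms: none
Why: 1,2-Reduction of the conjugated ester by i-Bu2AlH at low temperature gives the allylic alcohol without touching the alkene or the silyl ether.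

Step 8
Reactants: 9 (E)-3-{4-(benzyloxy)-2-[(tert-butyldimethylsilyl)oxy]phenyl}prop-2-en-1-ol
Product: 10 diethyl (E)-3-{4-(benzyloxy)-2-[(tert-butyldimethylsilyl)oxy]phenyl}allyl phosphate
Conditions: ClP(O)(OEt)2, Et3N, DMAP (cat.), CH2Cl2, 0 °C
Reagents that add atoms: diethyl chlorophosphate, CCOP(=O)(Cl)OCC
Why: O-Phosphorylation of the primary allylic alcohol; a phosphate is the usual leaving group for copper-catalysed SN2′ substitution, and 10 is used promptly because the electron-rich cinnamyl system ionises easily.

Step 9
Reactants: 5 8-bromo-6-iodo-3,5,7,3',4'-penta-O-benzyl-(+)-catechin; 10 diethyl (E)-3-{4-(benzyloxy)-2-[(tert-butyldimethylsilyl)oxy]phenyl}allyl phosphate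
Product: 12 8-bromo-6-[(1R)-1-{4-(benzyloxy)-2-[(tert-butyldimethylsilyl)oxy]phenyl}prop-2-en-1-yl]-3,5,7,3',4'-penta-O-benzyl-(+)-catechin, via arylmagnesium chloride 11 (not isolated)
Conditions: 5, i-PrMgCl·LiCl, THF, −20 → 0 °C; then slow addition to 10, CuCl (5 mol %), C2-symmetric 4,5-diphenyl-1,3-bis(arylmethyl)imidazolinium chloride (6 mol %), CH2Cl2, −78 °C
Reagents that add atoms: none
Why: Iodine–magnesium exchange takes the C6 iodide and leaves the C8 bromide, and 11 then enters a copper-catalysed enantioselective SN2′ allylic arylation of a cinnamyl electrophile: the aryl-copper NHC complex adds to the γ-carbon anti to the phosphate and reductive elimination from the σ-allyl trivalent copper species gives the branched 1,1-diarylpropene. The ligand decides which face of the γ-carbon is attacked and its antipode is chosen to give the (R) centre; because rings D and F are enantiopure, a minor C4 epimer is a diastereomer and can be removed.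

Step 10
Reactants: 12 8-bromo-6-[(1R)-1-{4-(benzyloxy)-2-[(tert-butyldimethylsilyl)oxy]phenyl}prop-2-en-1-yl]-3,5,7,3',4'-penta-O-benzyl-(+)-catechin
Product: 13 8-bromo-6-{(1R)-1-[4-(benzyloxy)-2-hydroxyphenyl]prop-2-en-1-yl}-3,5,7,3',4'-penta-O-benzyl-(+)-catechin
Conditions: n-Bu4NF, AcOH, THF, 0 °C
Reagents that add atoms: none
Why: Fluoride-induced cleavage of the aryl silyl ether; acetic acid buffers the phenoxide so that the doubly benzylic allylic C–H is not deprotonated and the alkene does not migrate.

Step 11
Reactants: 13 8-bromo-6-{(1R)-1-[4-(benzyloxy)-2-hydroxyphenyl]prop-2-en-1-yl}-3,5,7,3',4'-penta-O-benzyl-(+)-catechin; 14 3,4-bis(benzyloxy)benzoic acid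
Product: 15 5-(benzyloxy)-2-[(1R)-1-(8-bromo-3,5,7,3',4'-penta-O-benzylcatechin-6-yl)prop-2-en-1-yl]phenyl 3,4-bis(benzyloxy)benzoate
Conditions: DCC, DMAP, CH2Cl2, rt
Reagents that add atoms: none
Why: Steglich esterification (carbodiimide activation, acyl transfer by DMAP) acylates the hindered phenol under neutral conditions that leave the C4 centre and the vinyl group alone.

Step 12
Reactants: 15 5-(benzyloxy)-2-[(1R)-1-(8-bromo-3,5,7,3',4'-penta-O-benzylcatechin-6-yl)prop-2-en-1-yl]phenyl 3,4-bis(benzyloxy)benzoate
Product: 16 8-bromo-6-{(1R)-1-[4-(benzyloxy)-2-({1-[3,4-bis(benzyloxy)phenyl]vinyl}oxy)phenyl]prop-2-en-1-yl}-3,5,7,3',4'-penta-O-benzyl-(+)-catechin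
Conditions: Cp2TiMe2 (3 equiv), toluene, 70 °C, dark; filtration through basic Al2O3
Reagents that add atoms: dimethyltitanocene Cp2TiMe2, C[Ti+2]C.c1cc[cH-]c1.c1cc[cH-]c1
Why: Petasis methylenation: Cp2TiMe2 loses methane on warming to give Cp2Ti=CH2, which converts the aryl ester C=O into C=CH2 through an oxatitanacyclobutane; the ester carbonyl reacts faster than the monosubstituted alkene and the non-acidic, non-basic reagent leaves C4 alone. The enol ether is acid-sensitive and is handled on base-washed supports.

Step 13
Reactants: 16 8-bromo-6-{(1R)-1-[4-(benzyloxy)-2-({1-[3,4-bis(benzyloxy)phenyl]vinyl}oxy)phenyl]prop-2-en-1-yl}-3,5,7,3',4'-penta-O-benzyl-(+)-catechin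
Product: 17 (4R)-7-(benzyloxy)-2-[3,4-bis(benzyloxy)phenyl]-4-(8-bromo-3,5,7,3',4'-penta-O-benzylcatechin-6-yl)-4H-chromene (the perbenzylated 4-arylflav-2-ene)
Conditions: RuCl2(=CHPh)(PCy3)(H2IMes) (second-generation Grubbs catalyst, 10 mol % in two portions), 1,4-benzoquinone (20 mol %), toluene (0.01 M), 80 °C, Ar sparge
Reagents that add atoms: none
Why: Ring-closing metathesis of an enol ether with a terminal alkene. The ruthenium benzylidene first exchanges onto the monosubstituted C4 vinyl group, the resulting alkylidene at C3 adds across the 1,1-disubstituted aryl vinyl ether to a ruthenacyclobutane, and cycloreversion releases the C2=C3 bond and Ru=CH2, which carries the chain with loss of ethylene. The closest known reaction type is the sequence of ester methylenation and enol ether ring-closing metathesis that gives 4H-chromenes and benzofurans from esters of 2-allyl- and 2-vinylphenols. Ring C closes as a six-membered ring with the new double bond endocyclic, by intramolecular [2+2] cycloaddition and retro-[2+2]; the arene holds the C4 carbon and the ether oxygen cis, which favours closure over dimerisation at high dilution. No stereocentre is formed, and the C4 centre from step 9 is a spectator as long as the doubly benzylic allylic double bond does not migrate. The selectivity needed is chemoselectivity: initiation at the vinyl group and not at the gem-disubstituted enol ether (which reacts slowly for steric reasons and would give an unreactive Fischer-type carbene), and no ruthenium hydride isomerisation. The first is secured by the substitution pattern of 16, the second by 1,4-benzoquinone as hydride scavenger and by sweeping out ethylene. Benzyl ethers and the aryl bromide are inert to the catalyst.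

Step 14
Reactants: 17 (4R)-7-(benzyloxy)-2-[3,4-bis(benzyloxy)phenyl]-4-(8-bromo-3,5,7,3',4'-penta-O-benzylcatechin-6-yl)-4H-chromene
Product: 19 (2S,3R,4R)-7-(benzyloxy)-2-[3,4-bis(benzyloxy)phenyl]-4-(8-bromo-3,5,7,3',4'-penta-O-benzylcatechin-6-yl)chroman-3-ol, via 3-borylflavan 18 (not isolated)
Conditions: BH3·SMe2 (3 equiv), THF, 0 °C → rt; then 3 M NaOH, 30 % H2O2, 0 °C
Reagents that add atoms: hydrogen peroxide, OO
Why: Hydroboration–oxidation of the enol ether: H–B adds syn with boron at C3 (β to oxygen, the less substituted carbon) from the face opposite the pseudo-axial ring D substituent at C4, and oxidation proceeds with retention. This sets C2 (H cis to the C3 oxygen, ring B trans) and C3 (hydroxyl trans to ring D), i.e. the 2,3-trans-3,4-trans triad; prompt oxidation at low temperature forestalls β-elimination of the β-aryloxy borane.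

Step 15
Reactants: 19 (2S,3R,4R)-7-(benzyloxy)-2-[3,4-bis(benzyloxy)phenyl]-4-(8-bromo-3,5,7,3',4'-penta-O-benzylcatechin-6-yl)chroman-3-ol
Product: 20 target
Conditions: H2 (1 atm), Pd(OH)2/C, Et3N, THF/MeOH/H2O, rt
Reagents that add atoms: none
Why: Hydrogenolysis of the eight benzyl ethers and hydrodebromination of C8–Br on Pd(OH)2/C in one operation; Et3N takes up HBr so that the interflavan bond and the C2–O1 bonds never see acid, and no stereocentre is touched.

## Compound list

1 | (+)-catechin, (2R,3S) | Oc1cc(O)cc2c1C[C@H](O)[C@@H](c1ccc(O)c(O)c1)O2 | starting material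
2 | 5,7,3',4'-tetra-O-benzyl-(+)-catechin | c1ccccc1COc1cc(OCc3ccccc3)cc2c1C[C@H](O)[C@@H](c1ccc(OCc3ccccc3)c(OCc3ccccc3)c1)O2 | intermediate
3 | 8-bromo-5,7,3',4'-tetra-O-benzyl-(+)-catechin | c1ccccc1COc1cc(OCc3ccccc3)c(Br)c2c1C[C@H](O)[C@@H](c1ccc(OCc3ccccc3)c(OCc3ccccc3)c1)O2 | intermediate
4 | 8-bromo-3,5,7,3',4'-penta-O-benzyl-(+)-catechin | c1ccccc1COc1cc(OCc3ccccc3)c(Br)c2c1C[C@H](OCc1ccccc1)[C@@H](c1ccc(OCc3ccccc3)c(OCc3ccccc3)c1)O2 | intermediate
5 | 8-bromo-6-iodo-3,5,7,3',4'-penta-O-benzyl-(+)-catechin | c1ccccc1COc1c(I)c(OCc3ccccc3)c(Br)c2c1C[C@H](OCc1ccccc1)[C@@H](c1ccc(OCc3ccccc3)c(OCc3ccccc3)c1)O2 | intermediate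
6 | 4-(benzyloxy)-2-hydroxybenzaldehyde | O=Cc1ccc(OCc2ccccc2)cc1O | starting material
7 | 4-(benzyloxy)-2-[(tert-butyldimethylsilyl)oxy]benzaldehyde | O=Cc1ccc(OCc2ccccc2)cc1O[Si](C)(C)C(C)(C)C | intermediate
8 | ethyl (E)-3-{4-(benzyloxy)-2-[(tert-butyldimethylsilyl)oxy]phenyl}acrylate | CCOC(=O)/C=C/c1ccc(OCc2ccccc2)cc1O[Si](C)(C)C(C)(C)C | intermediate
9 | (E)-3-{4-(benzyloxy)-2-[(tert-butyldimethylsilyl)oxy]phenyl}prop-2-en-1-ol | OC/C=C/c1ccc(OCc2ccccc2)cc1O[Si](C)(C)C(C)(C)C | intermediate
10 | diethyl (E)-3-{4-(benzyloxy)-2-[(tert-butyldimethylsilyl)oxy]phenyl}allyl phosphate | CCOP(=O)(OCC)OC/C=C/c1ccc(OCc2ccccc2)cc1O[Si](C)(C)C(C)(C)C | intermediate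
11 | (8-bromo-3,5,7,3',4'-penta-O-benzylcatechin-6-yl)magnesium chloride (not isolated) | c1ccccc1COc1c([Mg]Cl)c(OCc3ccccc3)c(Br)c2c1C[C@H](OCc1ccccc1)[C@@H](c1ccc(OCc3ccccc3)c(OCc3ccccc3)c1)O2 | intermediate
12 | 8-bromo-6-[(1R)-1-{4-(benzyloxy)-2-[(tert-butyldimethylsilyl)oxy]phenyl}prop-2-en-1-yl]-3,5,7,3',4'-penta-O-benzyl-(+)-catechin | CC(C)(C)[Si](C)(C)Oc1cc(OCc2ccccc2)ccc1[C@@H](C=C)c1c(OCc2ccccc2)c(Br)c2c(c1OCc1ccccc1)C[C@H](OCc1ccccc1)[C@@H](c1ccc(OCc3ccccc3)c(OCc3ccccc3)c1)O2 | intermediate
13 | 8-bromo-6-{(1R)-1-[4-(benzyloxy)-2-hydroxyphenyl]prop-2-en-1-yl}-3,5,7,3',4'-penta-O-benzyl-(+)-catechin | Oc1cc(OCc2ccccc2)ccc1[C@@H](C=C)c1c(OCc2ccccc2)c(Br)c2c(c1OCc1ccccc1)C[C@H](OCc1ccccc1)[C@@H](c1ccc(OCc3ccccc3)c(OCc3ccccc3)c1)O2 | intermediate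
14 | 3,4-bis(benzyloxy)benzoic acid | OC(=O)c1ccc(OCc2ccccc2)c(OCc2ccccc2)c1 | starting material
15 | 5-(benzyloxy)-2-[(1R)-1-(8-bromo-3,5,7,3',4'-penta-O-benzylcatechin-6-yl)prop-2-en-1-yl]phenyl 3,4-bis(benzyloxy)benzoate | O=C(Oc1cc(OCc2ccccc2)ccc1[C@@H](C=C)c1c(OCc2ccccc2)c(Br)c2c(c1OCc1ccccc1)C[C@H](OCc1ccccc1)[C@@H](c1ccc(OCc3ccccc3)c(OCc3ccccc3)c1)O2)c1ccc(OCc2ccccc2)c(OCc2ccccc2)c1 | intermediate
16 | 1-[3,4-bis(benzyloxy)phenyl]vinyl ether of phenol 13 (metathesis precursor, (R) at the diarylmethine carbon) | C=C(Oc1cc(OCc2ccccc2)ccc1[C@@H](C=C)c1c(OCc2ccccc2)c(Br)c2c(c1OCc1ccccc1)C[C@H](OCc1ccccc1)[C@@H](c1ccc(OCc3ccccc3)c(OCc3ccccc3)c1)O2)c1ccc(OCc2ccccc2)c(OCc2ccccc2)c1 | intermediate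
17 | (4R)-7-(benzyloxy)-2-[3,4-bis(benzyloxy)phenyl]-4-(8-bromo-3,5,7,3',4'-penta-O-benzylcatechin-6-yl)-4H-chromene | c1ccccc1COc1ccc2c(c1)OC(c1ccc(OCc3ccccc3)c(OCc3ccccc3)c1)=C[C@H]2c1c(OCc3ccccc3)c(Br)c3c(c1OCc1ccccc1)C[C@H](OCc1ccccc1)[C@@H](c1ccc(OCc4ccccc4)c(OCc4ccccc4)c1)O3 | intermediate
18 | 3-boryl analogue of 19 (BH2 at C3 in place of OH, same orientation; not isolated) | c1ccccc1COc1ccc2c(c1)O[C@@H](c1ccc(OCc3ccccc3)c(OCc3ccccc3)c1)[C@H](B)[C@H]2c1c(OCc3ccccc3)c(Br)c3c(c1OCc1ccccc1)C[C@H](OCc1ccccc1)[C@@H](c1ccc(OCc4ccccc4)c(OCc4ccccc4)c1)O3 | intermediate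
19 | (2S,3R,4R)-7-(benzyloxy)-2-[3,4-bis(benzyloxy)phenyl]-4-(8-bromo-3,5,7,3',4'-penta-O-benzylcatechin-6-yl)chroman-3-ol | c1ccccc1COc1ccc2c(c1)O[C@@H](c1ccc(OCc3ccccc3)c(OCc3ccccc3)c1)[C@H](O)[C@H]2c1c(OCc3ccccc3)c(Br)c3c(c1OCc1ccccc1)C[C@H](OCc1ccccc1)[C@@H](c1ccc(OCc4ccccc4)c(OCc4ccccc4)c1)O3 | intermediate
20 | target, upper unit (2S,3R,4R), lower unit (2R,3S) | Oc1ccc2c(c1)O[C@@H](c1ccc(O)c(O)c1)[C@H](O)[C@H]2c1c(O)cc2c(c1O)C[C@H](O)[C@@H](c1ccc(O)c(O)c1)O2 | target

## Step count and risks

Total step count: 15. Longest linear sequence: 11 steps (1 to 20 through steps 1–4 and 9–15; the branch from 6 through steps 5–8 is equally long).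

**Step 13 (key step).** The most likely failure is slow closure on the crowded, gem-disubstituted enol ether. The catalyst then decays to ruthenium hydrides that move the C4 vinyl double bond into conjugation with both arenes, which destroys the C4 centre; dimerisation through the vinyl groups is the second risk. Fallback, setting out from ester 15 and returning at 17 (it also bypasses the acid-sensitive 16): a titanium ethylidene made by the Takai–Utimoto protocol (TiCl4, Zn, PbCl2 cat., TMEDA, CH3CHBr2, THF) first exchanges onto the vinyl group. The resulting titanium alkylidene then olefinates the ester carbonyl intramolecularly, so ring C closes by carbonyl–olefin metathesis instead of olefin–olefin metathesis.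

**Step 9.** The hindered arylmagnesium 11 may transmetalate and reductively eliminate slowly, so that linear SN2 product and biaryl formation compete. The ligand may also exert little facial control in the presence of THF and LiCl carried over from the exchange. Fallback, setting out from aldehyde 7 and from 11 and returning at 17: substrate-controlled transfer of chirality instead of catalyst control.
- 7 is condensed with Ph3P=CHC(O)CH3 to the (E)-enone F1.
- Corey–Bakshi–Shibata reduction with (R)-2-methyl-CBS-oxazaborolidine and BH3·SMe2 (alkenyl as the large group) should give the (S)-allylic alcohol F2.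
- F2 is esterified with picolinic acid (DCC, DMAP) to the picolinate F3.
- The arylcopper from 11 and CuBr·SMe2 substitutes F3 in the anti-SN2′ sense, the pyridine nitrogen binding magnesium and activating the leaving group. This should give the (E)-1,1-diarylbut-2-ene F4 with the (R) diarylmethine centre.
- F4 carries a propenyl in place of the vinyl group. It is desilylated to the phenol F5, esterified with 14 to the ester F6 and methylenated to the enol ether F7, as in steps 10–12.
- Ring-closing metathesis of F7 under the conditions of step 13 expels propene and gives 17.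

**Step 14.** Facial discrimination by ring D could be incomplete, or the β-aryloxy organoborane 18 could eliminate and open ring C before oxidation. Fallback, setting out from 17 and returning at 19: dihydroxylation with OsO4 (cat.) and N-methylmorpholine N-oxide on the face opposite ring D gives the cyclic hemiketal diol F8. Ionic reduction with Et3SiH and BF3·OEt2 at −78 °C removes the C2 hydroxyl through the 2-aryl oxocarbenium ion, hydride again entering anti to ring D.

**Step 15.** Hydrodebromination may lag behind debenzylation, leaving brominated polyphenols that are hard to separate, or HBr may build up locally and cleave the interflavan bond. Fallback, setting out from 19 and returning at 20: the bromine is removed first by bromine–lithium exchange (n-BuLi, 2.2 equiv, THF, −78 °C, then MeOH) to give the bromine-free octabenzyl ether F9, which is hydrogenolysed over Pd(OH)2/C without base.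

## Further compounds

F1 | step 9 | (E)-4-{4-(benzyloxy)-2-[(tert-butyldimethylsilyl)oxy]phenyl}but-3-en-2-one | CC(=O)/C=C/c1ccc(OCc2ccccc2)cc1O[Si](C)(C)C(C)(C)C
F2 | step 9 | (S,E)-4-{4-(benzyloxy)-2-[(tert-butyldimethylsilyl)oxy]phenyl}but-3-en-2-ol | C[C@H](O)/C=C/c1ccc(OCc2ccccc2)cc1O[Si](C)(C)C(C)(C)C
F3 | step 9 | (S,E)-4-{4-(benzyloxy)-2-[(tert-butyldimethylsilyl)oxy]phenyl}but-3-en-2-yl pyridine-2-carboxylate | C[C@H](OC(=O)c1ccccn1)/C=C/c1ccc(OCc2ccccc2)cc1O[Si](C)(C)C(C)(C)C
F4 | step 9 | 8-bromo-6-[(1R,2E)-1-{4-(benzyloxy)-2-[(tert-butyldimethylsilyl)oxy]phenyl}but-2-en-1-yl]-3,5,7,3',4'-penta-O-benzyl-(+)-catechin | CC(C)(C)[Si](C)(C)Oc1cc(OCc2ccccc2)ccc1[C@@H](/C=C/C)c1c(OCc2ccccc2)c(Br)c2c(c1OCc1ccccc1)C[C@H](OCc1ccccc1)[C@@H](c1ccc(OCc3ccccc3)c(OCc3ccccc3)c1)O2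
F5 | step 9 | 8-bromo-6-{(1R,2E)-1-[4-(benzyloxy)-2-hydroxyphenyl]but-2-en-1-yl}-3,5,7,3',4'-penta-O-benzyl-(+)-catechin | Oc1cc(OCc2ccccc2)ccc1[C@@H](/C=C/C)c1c(OCc2ccccc2)c(Br)c2c(c1OCc1ccccc1)C[C@H](OCc1ccccc1)[C@@H](c1ccc(OCc3ccccc3)c(OCc3ccccc3)c1)O2
F6 | step 9 | 5-(benzyloxy)-2-[(1R,2E)-1-(8-bromo-3,5,7,3',4'-penta-O-benzylcatechin-6-yl)but-2-en-1-yl]phenyl 3,4-bis(benzyloxy)benzoate | O=C(Oc1cc(OCc2ccccc2)ccc1[C@@H](/C=C/C)c1c(OCc2ccccc2)c(Br)c2c(c1OCc1ccccc1)C[C@H](OCc1ccccc1)[C@@H](c1ccc(OCc3ccccc3)c(OCc3ccccc3)c1)O2)c1ccc(OCc2ccccc2)c(OCc2ccccc2)c1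
F7 | step 9 | 1-[3,4-bis(benzyloxy)phenyl]vinyl ether of phenol F5 | C=C(Oc1cc(OCc2ccccc2)ccc1[C@@H](/C=C/C)c1c(OCc2ccccc2)c(Br)c2c(c1OCc1ccccc1)C[C@H](OCc1ccccc1)[C@@H](c1ccc(OCc3ccccc3)c(OCc3ccccc3)c1)O2)c1ccc(OCc2ccccc2)c(OCc2ccccc2)c1
F8 | step 14 | (2S,3R,4R)-7-(benzyloxy)-2-[3,4-bis(benzyloxy)phenyl]-4-(8-bromo-3,5,7,3',4'-penta-O-benzylcatechin-6-yl)chromane-2,3-diol (hemiketal; both hydroxyls trans to ring D) | c1ccccc1COc1ccc2c(c1)O[C@@](O)(c1ccc(OCc3ccccc3)c(OCc3ccccc3)c1)[C@H](O)[C@H]2c1c(OCc3ccccc3)c(Br)c3c(c1OCc1ccccc1)C[C@H](OCc1ccccc1)[C@@H](c1ccc(OCc4ccccc4)c(OCc4ccccc4)c1)O3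
F9 | step 15 | (2S,3R,4R)-7-(benzyloxy)-2-[3,4-bis(benzyloxy)phenyl]-4-(3,5,7,3',4'-penta-O-benzylcatechin-6-yl)chroman-3-ol | c1ccccc1COc1ccc2c(c1)O[C@@H](c1ccc(OCc3ccccc3)c(OCc3ccccc3)c1)[C@H](O)[C@H]2c1c(OCc3ccccc3)cc3c(c1OCc1ccccc1)C[C@H](OCc1ccccc1)[C@@H](c1ccc(OCc4ccccc4)c(OCc4ccccc4)c1)O3
F0 | step 13 | none | none
A1 | alternative 1 | 3-O,5-O-diisopropylsilylene-bridged hepta-O-benzyl derivative of the target | c1ccccc1COc1ccc2c(c1)O[C@@H](c1ccc(OCc3ccccc3)c(OCc3ccccc3)c1)[C@@H]3O[Si](C(C)C)(C(C)C)Oc4c([C@H]32)c(OCc6ccccc6)cc5c4C[C@H](OCc4ccccc4)[C@@H](c4ccc(OCc6ccccc6)c(OCc6ccccc6)c4)O5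
A2 | alternative 2 | hepta-O-benzyl derivative of the target with free 5- and 7-hydroxyls on ring D | c1ccccc1COc1ccc2c(c1)O[C@@H](c1ccc(OCc3ccccc3)c(OCc3ccccc3)c1)[C@H](OCc1ccccc1)[C@H]2c4c(O)cc5c(c4O)C[C@H](OCc4ccccc4)[C@@H](c4ccc(OCc6ccccc6)c(OCc6ccccc6)c4)O5
A3 | alternative 3 | octa-O-benzyl derivative of the target with free 3-hydroxyl on ring F | c1ccccc1COc1ccc2c(c1)O[C@@H](c1ccc(OCc3ccccc3)c(OCc3ccccc3)c1)[C@H](OCc1ccccc1)[C@H]2c4c(OCc5ccccc5)cc5c(c4OCc4ccccc4)C[C@H](O)[C@@H](c4ccc(OCc6ccccc6)c(OCc6ccccc6)c4)O5
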